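**Plan**

- Locants are those of the octahydroazulene name of the target: C3 carbinol (isopropyl), C3a ring-fusion CH, C4 aroyloxy carbon, C5 CH2, C6 methyl-bearing alkene carbon, C7, C8 tigloyloxy carbon, C8a quaternary carbon. The retrosynthesis cuts the two ester C–O bonds, then C3–C3a (aldol), then C5–C6 and C8–C8a together.
- Enabling feature: in the seven-membered ring the allyl unit C6=C7–C8(O) bridges C5 and C8a of the four-carbon unit C5–C4(O)–C3a–C8a. With C4 as a ketone masked as its C3a=C4 silyl enol ether, this is the 1,4-cycloheptadiene that a vinylcarbene (C6 as carbene carbon) and a 2-siloxy-1,3-diene give by cyclopropanation and Cope shift (formal [4+3]).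
- Forward: two achiral open-chain pieces, (Z)-siloxydiene ketone 9 (five steps) and (E)-4-siloxy vinyldiazoacetate 13 (two steps), give the seven-membered ring. The enol silane left behind then closes the five-membered ring onto the side-chain ketone (Mukaiyama aldol). Reductions (ketone to alcohol, ester to methyl) and two acylations finish.
- Stereochemistry: C8/C8a relative configuration comes from the boat Cope transition state (E-OTBS and E-methyl end up cis), absolute configuration from the chiral dirhodium carboxylate. C3a and C3 come from the tether-controlled aldol, C4 from chelate-controlled hydride addition, and the tiglate geometry from tiglic acid.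

Key step: step 8

Remark: the SMILES is read as a cis-fused ring system (C8a methyl and C3a hydrogen on the same face) carrying the E ester (tiglate); CIP descriptors below were derived from it by hand.

**Step 1**
Reactants: 1 pent-3-yn-2-one
Product: 2 (Z)-4-iodopent-3-en-2-one
Conditions: NaI, AcOH, 23 °C
Reagents that add atoms: sodium iodide, [Na+].[I-]
Why: Hydroiodination of an ynone (iodide conjugate addition, then protonation of the allenolate) is an anti addition and should give the (Z)-β-iodo enone with iodine cis to the acetyl group.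

**Step 2**
Reactants: 3 3-bromopropanoyl chloride; 4 N,O-dimethylhydroxylamine hydrochloride
Product: 5 3-bromo-N-methoxy-N-methylpropanamide
Conditions: pyridine (2.1 equiv), CH2Cl2, 0 °C
Reagents that add atoms: none
Why: N-Acylation of the hydroxylamine by the acid chloride (Weinreb amide formation); cold pyridine avoids β-elimination of HBr.

**Step 3**
Reactants: 5 3-bromo-N-methoxy-N-methylpropanamide; 2 (Z)-4-iodopent-3-en-2-one
Product: 7 (Z)-N-methoxy-N,4-dimethyl-6-oxohept-4-enamide, via alkylzinc bromide 6 (not isolated)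
Conditions: Zn dust, LiCl, THF, 40 °C; then 2, Pd(PPh3)4 (3 mol%, zerovalent palladium), THF, 23 °C
Reagents that add atoms: none
Why: Zinc insertion gives the chelate-stabilised amide homoenolate, and Negishi coupling at the β-iodo enone proceeds with retention of alkene geometry, which places the chain cis to the acetyl group.

**Step 4**
Reactants: 7 (Z)-N-methoxy-N,4-dimethyl-6-oxohept-4-enamide
Product: 8 (Z)-6-[(tert-butyldimethylsilyl)oxy]-N-methoxy-N,4-dimethylhepta-4,6-dienamide
Conditions: TBSOTf, Et3N, CH2Cl2, −78 → 0 °C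
Reagents that add atoms: tert-butyldimethylsilyl trifluoromethanesulfonate, CC(C)(C)[Si](C)(C)OS(=O)(=O)C(F)(F)F
Why: Soft enolisation at the ketone methyl group gives the cross-conjugated 2-siloxy diene (silyl enol ether formation); the amide is not enolised and the trisubstituted alkene keeps its geometry.

**Step 5**
Reactants: 8 (Z)-6-[(tert-butyldimethylsilyl)oxy]-N-methoxy-N,4-dimethylhepta-4,6-dienamide
Product: 9 (Z)-8-[(tert-butyldimethylsilyl)oxy]-2,6-dimethylnona-6,8-dien-3-one
Conditions: iPrMgCl, THF, −20 → 0 °C; aq. NaH2PO4/Na2HPO4 buffer (pH 7)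
Reagents that add atoms: isopropylmagnesium chloride, CC(C)[Mg]Cl
Why: Weinreb ketone synthesis: the chelated tetrahedral adduct stops at the ketone and the silyl dienol ether is inert to the Grignard reagent, so the isopropyl ketone appears only after the enol ether is in place.

**Step 6**
Reactants: 10 2-[(tert-butyldimethylsilyl)oxy]acetaldehyde; 11 ethyl diazoacetate
Product: 12 ethyl 4-[(tert-butyldimethylsilyl)oxy]-2-diazo-3-hydroxybutanoate (racemic)
Conditions: DBU (10 mol%), MeCN, 23 °C
Reagents that add atoms: none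
Why: DBU-catalysed aldol-type addition of the diazoacetate carbon to the aldehyde; the carbinol stereocenter is removed in the next step.

**Step 7**
Reactants: 12 ethyl 4-[(tert-butyldimethylsilyl)oxy]-2-diazo-3-hydroxybutanoate
Product: 13 ethyl (E)-4-[(tert-butyldimethylsilyl)oxy]-2-diazobut-3-enoate
Conditions: POCl3, Et3N, CH2Cl2, 0 °C; used at once
Reagents that add atoms: none
Why: Dehydration of a β-hydroxy α-diazo ester through its dichlorophosphate is the standard entry to vinyldiazoacetates and should give the conjugated E enol ether.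

**Step 8**
Reactants: 9 (Z)-8-[(tert-butyldimethylsilyl)oxy]-2,6-dimethylnona-6,8-dien-3-one; 13 ethyl (E)-4-[(tert-butyldimethylsilyl)oxy]-2-diazobut-3-enoate
Product: 15 ethyl (3R,4R)-3,6-bis[(tert-butyldimethylsilyl)oxy]-4-methyl-4-(4-methyl-3-oxopentyl)cyclohepta-1,5-diene-1-carboxylate, via cis-divinylcyclopropane 14 (not isolated)
Conditions: Rh2(S-DOSP)4 (1 mol%, divalent rhodium), hexanes, −40 → 23 °C, slow addition of 13 (1.5 equiv); then PhMe, 80 °C
Reagents that add atoms: none
Why: The catalyst turns 13 into a rhodium vinylcarbenoid that cyclopropanates the terminal silyloxy-substituted double bond of 9 through its CH2 carbon to give cis-divinylcyclopropane 14, which on warming undergoes a Cope ([3,3]) shift through a boat transition state; the closest known reaction type is the rhodium-catalysed tandem cyclopropanation/Cope rearrangement (formal [4+3] cycloaddition) of vinyldiazoacetates with 2-siloxy dienes. The three-membered ring closes by [2+1] carbene addition (making C1–C7 of 15) and the seven-membered ring by the [3,3] shift, a ring expansion of the cyclopropane across the two vinyl termini (making C3–C4). In the boat the E substituents of both vinyl termini (OTBS on the carbenoid arm, methyl on the diene arm) point outward, so OTBS at C3 and methyl at C4 should end up cis, while the Z chain points inward, which slows the shift and is the reason for heating. Absolute configuration comes from the carbenoid face left open by the chiral carboxylate ligands in the cyclopropanation and is passed on by the concerted shift; the S catalyst is chosen on the usual sense of induction of the DOSP catalysts with vinyldiazoacetates, and the antipodal catalyst would give the antipode. The step needs site selectivity for the electron-rich 1,1-disubstituted alkene over the trisubstituted alkene, the ketone and the enol ether of 13 (secured by electronic activation, low steric demand and slow addition), and a concerted path instead of zwitterionic collapse to a [3+2] cyclopentene (secured by the hydrocarbon solvent and the E-silyloxy group that blocks vinylogous attack).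

**Step 9**
Reactants: 15 ethyl (3R,4R)-3,6-bis[(tert-butyldimethylsilyl)oxy]-4-methyl-4-(4-methyl-3-oxopentyl)cyclohepta-1,5-diene-1-carboxylate
Product: 16 ethyl (3R,3aR,8R,8aR)-8-[(tert-butyldimethylsilyl)oxy]-3-hydroxy-8a-methyl-4-oxo-3-(propan-2-yl)-1,2,3,3a,4,5,8,8a-octahydroazulene-6-carboxylate
Conditions: TiCl4, CH2Cl2, −78 °C; aq. NaHCO3
Reagents that add atoms: none
Why: Intramolecular Mukaiyama aldol addition, 5-(enolexo)-exo-trig: the enol silane left by step 8 attacks the TiCl4-activated ketone on the face that carries the tether, which forces the cis ring fusion (C3a), and the isopropyl group should take the convex face with the titanium-bound oxygen turned towards the enol oxygen, which sets C3.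

**Step 10**
Reactants: 16 ethyl (3R,3aR,8R,8aR)-8-[(tert-butyldimethylsilyl)oxy]-3-hydroxy-8a-methyl-4-oxo-3-(propan-2-yl)-1,2,3,3a,4,5,8,8a-octahydroazulene-6-carboxylate
Product: 17 (3R,3aS,4R,8R,8aR)-8-[(tert-butyldimethylsilyl)oxy]-6-(hydroxymethyl)-8a-methyl-3-(propan-2-yl)-1,2,3,3a,4,5,8,8a-octahydroazulene-3,4-diol
Conditions: iBu2AlH (6 equiv), THF, −78 → −20 °C; aq. KNaC4H4O6 (potassium sodium tartrate)
Reagents that add atoms: none
Why: The aluminium alkoxide at C3 chelates the C4 ketone and a second hydride should add from the open convex face, syn to the C3a hydrogen (chelation-controlled reduction of a β-hydroxy ketone to the cis 1,3-diol), while the enoate is reduced to the allylic alcohol under non-enolising conditions.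

**Step 11**
Reactants: 17 (3R,3aS,4R,8R,8aR)-8-[(tert-butyldimethylsilyl)oxy]-6-(hydroxymethyl)-8a-methyl-3-(propan-2-yl)-1,2,3,3a,4,5,8,8a-octahydroazulene-3,4-diol
Product: 19 (3R,3aS,4R,8R,8aR)-8-[(tert-butyldimethylsilyl)oxy]-6,8a-dimethyl-3-(propan-2-yl)-1,2,3,3a,4,5,8,8a-octahydroazulene-3,4-diol, via allylic sulfate 18 (not isolated)
Conditions: SO3·pyridine (1.1 equiv), THF, 0 °C; then LiAlH4, 0 → 23 °C
Reagents that add atoms: none
Why: The primary allylic alcohol is sulfated selectively and hydride displaces sulfate at the primary carbon (Corey–Achiwa deoxygenation), which turns CH2OH into CH3 without allylic transposition.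

**Step 12**
Reactants: 19 (3R,3aS,4R,8R,8aR)-8-[(tert-butyldimethylsilyl)oxy]-6,8a-dimethyl-3-(propan-2-yl)-1,2,3,3a,4,5,8,8a-octahydroazulene-3,4-diol; 20 4-acetoxybenzoyl chloride
Product: 21 (3R,3aS,4R,8R,8aR)-8-[(tert-butyldimethylsilyl)oxy]-3-hydroxy-6,8a-dimethyl-3-(propan-2-yl)-1,2,3,3a,4,5,8,8a-octahydroazulen-4-yl 4-acetoxybenzoate
Conditions: pyridine, DMAP (cat.), CH2Cl2, 0 → 23 °C
Reagents that add atoms: none
Why: DMAP-catalysed acylation of the only secondary alcohol; the tertiary C3 hydroxyl is too hindered and C8 is still silylated.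

**Step 13**
Reactants: 21 (3R,3aS,4R,8R,8aR)-8-[(tert-butyldimethylsilyl)oxy]-3-hydroxy-6,8a-dimethyl-3-(propan-2-yl)-1,2,3,3a,4,5,8,8a-octahydroazulen-4-yl 4-acetoxybenzoate
Product: 22 (3R,3aS,4R,8R,8aR)-3,8-dihydroxy-6,8a-dimethyl-3-(propan-2-yl)-1,2,3,3a,4,5,8,8a-octahydroazulen-4-yl 4-acetoxybenzoate
Conditions: HF·pyridine, pyridine, THF, 0 → 23 °C
Reagents that add atoms: none
Why: Fluoride cleavage of the silyl ether under buffered acidic conditions that should leave the aryl acetate and the benzoate untouched.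

**Step 14**
Reactants: 22 (3R,3aS,4R,8R,8aR)-3,8-dihydroxy-6,8a-dimethyl-3-(propan-2-yl)-1,2,3,3a,4,5,8,8a-octahydroazulen-4-yl 4-acetoxybenzoate; 23 tiglic acid
Product: 25 (3R,3aS,4R,8R,8aR)-4-[(4-acetoxybenzoyl)oxy]-3-hydroxy-6,8a-dimethyl-3-(propan-2-yl)-1,2,3,3a,4,5,8,8a-octahydroazulen-8-yl (E)-2-methylbut-2-enoate, via mixed anhydride 24 (not isolated)
Conditions: 2,4,6-Cl3C6H2COCl, Et3N, PhMe, 23 °C; then 22, DMAP, 60 °C
Reagents that add atoms: none
Why: Yamaguchi esterification through the mixed anhydride acylates the hindered allylic alcohol next to the quaternary carbon with retention at C8; the tiglate is the stable E isomer, so no geometrical isomerisation is expected.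

**Step 15**
Reactants: 25 (3R,3aS,4R,8R,8aR)-4-[(4-acetoxybenzoyl)oxy]-3-hydroxy-6,8a-dimethyl-3-(propan-2-yl)-1,2,3,3a,4,5,8,8a-octahydroazulen-8-yl (E)-2-methylbut-2-enoate
Product: 26 (3R,3aS,4R,8R,8aR)-3-hydroxy-4-[(4-hydroxybenzoyl)oxy]-6,8a-dimethyl-3-(propan-2-yl)-1,2,3,3a,4,5,8,8a-octahydroazulen-8-yl (E)-2-methylbut-2-enoate
Conditions: pyrrolidine (3 equiv), CH2Cl2, 0 °C
Reagents that add atoms: none
Why: Aminolysis of the phenyl acetate, an activated ester, should be much faster than attack at the alkyl benzoate or the hindered tiglate.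

**Compound list**

1 | pent-3-yn-2-one | CC#CC(C)=O | starting material
2 | (Z)-4-iodopent-3-en-2-one | CC(=O)/C=C(/C)I | intermediate
3 | 3-bromopropanoyl chloride | O=C(Cl)CCBr | starting material
4 | N,O-dimethylhydroxylamine hydrochloride | CNOC.Cl | starting material
5 | 3-bromo-N-methoxy-N-methylpropanamide | CON(C)C(=O)CCBr | intermediate
6 | {3-[methoxy(methyl)amino]-3-oxopropyl}zinc bromide | CON(C)C(=O)CC[Zn]Br | intermediate (not isolated)
7 | (Z)-N-methoxy-N,4-dimethyl-6-oxohept-4-enamide | CON(C)C(=O)CC/C(C)=C\C(C)=O | intermediate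
8 | (Z)-6-[(tert-butyldimethylsilyl)oxy]-N-methoxy-N,4-dimethylhepta-4,6-dienamide | CON(C)C(=O)CC/C(C)=C\C(=C)O[Si](C)(C)C(C)(C)C | intermediate
9 | (Z)-8-[(tert-butyldimethylsilyl)oxy]-2,6-dimethylnona-6,8-dien-3-one | CC(C)C(=O)CC/C(C)=C\C(=C)O[Si](C)(C)C(C)(C)C | intermediate
10 | 2-[(tert-butyldimethylsilyl)oxy]acetaldehyde | CC(C)(C)[Si](C)(C)OCC=O | starting material
11 | ethyl diazoacetate | CCOC(=O)C=[N+]=[N-] | starting material
12 | ethyl 4-[(tert-butyldimethylsilyl)oxy]-2-diazo-3-hydroxybutanoate (racemic) | CCOC(=O)C(=[N+]=[N-])C(O)CO[Si](C)(C)C(C)(C)C | intermediate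
13 | ethyl (E)-4-[(tert-butyldimethylsilyl)oxy]-2-diazobut-3-enoate | CCOC(=O)C(=[N+]=[N-])/C=C/O[Si](C)(C)C(C)(C)C | intermediate
14 | ethyl (1S,2R)-2-[(tert-butyldimethylsilyl)oxy]-1-{(E)-2-[(tert-butyldimethylsilyl)oxy]ethenyl}-2-[(1Z)-2,6-dimethyl-5-oxohept-1-en-1-yl]cyclopropane-1-carboxylate (the two alkenyl groups cis) | CCOC(=O)[C@]1(/C=C/O[Si](C)(C)C(C)(C)C)C[C@@]1(O[Si](C)(C)C(C)(C)C)/C=C(C)\CCC(=O)C(C)C | intermediate (not isolated)
15 | ethyl (3R,4R)-3,6-bis[(tert-butyldimethylsilyl)oxy]-4-methyl-4-(4-methyl-3-oxopentyl)cyclohepta-1,5-diene-1-carboxylate (C3 silyloxy and C4 methyl cis) | CC(C)(C)[Si](C)(C)O[C@@H]1C=C(C(=O)OCC)CC(O[Si](C)(C)C(C)(C)C)=C[C@@]1(C)CCC(=O)C(C)C | intermediate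
16 | ethyl (3R,3aR,8R,8aR)-8-[(tert-butyldimethylsilyl)oxy]-3-hydroxy-8a-methyl-4-oxo-3-(propan-2-yl)-1,2,3,3a,4,5,8,8a-octahydroazulene-6-carboxylate (cis-fused) | CC(C)(C)[Si](C)(C)O[C@@H]1C=C(C(=O)OCC)CC(=O)[C@@H]2[C@@]1(C)CC[C@@]2(O)C(C)C | intermediate
17 | (3R,3aS,4R,8R,8aR)-8-[(tert-butyldimethylsilyl)oxy]-6-(hydroxymethyl)-8a-methyl-3-(propan-2-yl)-1,2,3,3a,4,5,8,8a-octahydroazulene-3,4-diol | CC(C)(C)[Si](C)(C)O[C@@H]1C=C(CO)C[C@@H](O)[C@@H]2[C@@]1(C)CC[C@@]2(O)C(C)C | intermediate
18 | pyridinium sulfate monoester of 17 at the primary allylic oxygen | CC(C)(C)[Si](C)(C)O[C@@H]1C=C(COS(=O)(=O)[O-])C[C@@H](O)[C@@H]2[C@@]1(C)CC[C@@]2(O)C(C)C.c1cc[nH+]cc1 | intermediate (not isolated)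
19 | (3R,3aS,4R,8R,8aR)-8-[(tert-butyldimethylsilyl)oxy]-6,8a-dimethyl-3-(propan-2-yl)-1,2,3,3a,4,5,8,8a-octahydroazulene-3,4-diol | CC(C)(C)[Si](C)(C)O[C@@H]1C=C(C)C[C@@H](O)[C@@H]2[C@@]1(C)CC[C@@]2(O)C(C)C | intermediate
20 | 4-acetoxybenzoyl chloride | CC(=O)Oc1ccc(cc1)C(Cl)=O | starting material
21 | (3R,3aS,4R,8R,8aR)-8-[(tert-butyldimethylsilyl)oxy]-3-hydroxy-6,8a-dimethyl-3-(propan-2-yl)-1,2,3,3a,4,5,8,8a-octahydroazulen-4-yl 4-acetoxybenzoate | CC(C)(C)[Si](C)(C)O[C@@H]1C=C(C)C[C@@H](OC(=O)c3ccc(OC(C)=O)cc3)[C@@H]2[C@@]1(C)CC[C@@]2(O)C(C)C | intermediate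
22 | (3R,3aS,4R,8R,8aR)-3,8-dihydroxy-6,8a-dimethyl-3-(propan-2-yl)-1,2,3,3a,4,5,8,8a-octahydroazulen-4-yl 4-acetoxybenzoate | O[C@@H]1C=C(C)C[C@@H](OC(=O)c3ccc(OC(C)=O)cc3)[C@@H]2[C@@]1(C)CC[C@@]2(O)C(C)C | intermediate
23 | tiglic acid, (E)-2-methylbut-2-enoic acid | C/C=C(\C)C(O)=O | starting material
24 | (E)-2-methylbut-2-enoic 2,4,6-trichlorobenzoic anhydride | C/C=C(\C)C(=O)OC(=O)c1c(Cl)cc(Cl)cc1Cl | intermediate (not isolated)
25 | (3R,3aS,4R,8R,8aR)-4-[(4-acetoxybenzoyl)oxy]-3-hydroxy-6,8a-dimethyl-3-(propan-2-yl)-1,2,3,3a,4,5,8,8a-octahydroazulen-8-yl (E)-2-methylbut-2-enoate | C/C=C(\C)C(=O)O[C@@H]1C=C(C)C[C@@H](OC(=O)c3ccc(OC(C)=O)cc3)[C@@H]2[C@@]1(C)CC[C@@]2(O)C(C)C | intermediate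
26 | (3R,3aS,4R,8R,8aR)-3-hydroxy-4-[(4-hydroxybenzoyl)oxy]-6,8a-dimethyl-3-(propan-2-yl)-1,2,3,3a,4,5,8,8a-octahydroazulen-8-yl (E)-2-methylbut-2-enoate | C/C=C(\C)C(=O)O[C@@H]1C=C(C)C[C@@H](OC(=O)c2ccc(O)cc2)[C@@H]2[C@@]1(C)CC[C@@]2(O)C(C)C | target

**Step count**

Total step count: 15.
Longest linear sequence: 12 steps (1 → 2 → 7 → 8 → 9 → 15 → 16 → 17 → 19 → 21 → 22 → 25 → 26; steps 1, 3, 4, 5, 8 to 15).

**Steps most likely to fail**

Step 8. Enantiofacial discrimination at the carbenoid may be incomplete with this trisubstituted silyl dienol ether, or a stepwise zwitterionic ring expansion may leak stereochemical information. The fallback replaces catalyst control by a classical resolution. It sets out from 19 of insufficient enantiomeric purity. Esterification of the C4 hydroxyl with (S)-2-methoxy-2-phenylacetic acid (DCC, DMAP, CH2Cl2) should give two diastereomers: (3R,3aS,4R,8R,8aR)-8-[(tert-butyldimethylsilyl)oxy]-3-hydroxy-6,8a-dimethyl-3-(propan-2-yl)-1,2,3,3a,4,5,8,8a-octahydroazulen-4-yl (S)-2-methoxy-2-phenylacetate F1 from 19, and the (3S,3aR,4S,8S,8aS) ester of the same acid F2 from the enantiomer of 19. These are separated by chromatography or crystallisation. Methanolysis of F1 (K2CO3, MeOH) returns 19 as a single enantiomer, where the route is rejoined.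

Step 9. The enol silane may attack the other face of the ketone (C3 epimer), or the titanium aldolate may undergo retro-aldol cleavage or β-elimination. The fallback uses an enolate aldol under equilibrating conditions instead of Lewis-acid addition of the enol silane. It sets out from 15. Buffered fluoride (TBAF, AcOH, THF, −20 °C) should cleave only the silyl enol ether and give ethyl (3R,4R)-3-[(tert-butyldimethylsilyl)oxy]-4-methyl-4-(4-methyl-3-oxopentyl)-6-oxocyclohept-1-ene-1-carboxylate F3. Soft enolisation with MgBr2·OEt2 and iPr2NEt in CH2Cl2 then closes the five-membered ring reversibly. The magnesium-chelated aldolate with the carbinol oxygen cis to the C4 ketone and the isopropyl group on the convex face is the expected thermodynamic sink, so the route is rejoined at 16.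

Step 10. Facial selectivity of hydride addition at C4 may be poor if chelate-controlled convex attack competes with internal delivery. The fallback makes the other epimer on purpose and inverts it during ester formation. It sets out from 16. Me4NBH(OAc)3 (AcOH, MeCN, −20 °C), which delivers hydride internally from the C3-bound borohydride, should give ethyl (3R,3aS,4S,8R,8aR)-8-[(tert-butyldimethylsilyl)oxy]-3,4-dihydroxy-8a-methyl-3-(propan-2-yl)-1,2,3,3a,4,5,8,8a-octahydroazulene-6-carboxylate F4. iBu2AlH then gives (3R,3aS,4S,8R,8aR)-8-[(tert-butyldimethylsilyl)oxy]-6-(hydroxymethyl)-8a-methyl-3-(propan-2-yl)-1,2,3,3a,4,5,8,8a-octahydroazulene-3,4-diol F5. SO3·pyridine followed by LiAlH4 gives (3R,3aS,4S,8R,8aR)-8-[(tert-butyldimethylsilyl)oxy]-6,8a-dimethyl-3-(propan-2-yl)-1,2,3,3a,4,5,8,8a-octahydroazulene-3,4-diol F6. A Mitsunobu reaction of F6 (PPh3, DIAD, 4-acetoxybenzoic acid, PhMe) installs the aroyl group with inversion at C4 and rejoins the route at 21.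

**Further compounds**

F1 | step 8 | (3R,3aS,4R,8R,8aR)-8-[(tert-butyldimethylsilyl)oxy]-3-hydroxy-6,8a-dimethyl-3-(propan-2-yl)-1,2,3,3a,4,5,8,8a-octahydroazulen-4-yl (S)-2-methoxy-2-phenylacetate | CC(C)(C)[Si](C)(C)O[C@@H]1C=C(C)C[C@@H](OC(=O)[C@@H](OC)c3ccccc3)[C@@H]2[C@@]1(C)CC[C@@]2(O)C(C)C
F2 | step 8 | (3S,3aR,4S,8S,8aS)-8-[(tert-butyldimethylsilyl)oxy]-3-hydroxy-6,8a-dimethyl-3-(propan-2-yl)-1,2,3,3a,4,5,8,8a-octahydroazulen-4-yl (S)-2-methoxy-2-phenylacetate | CC(C)(C)[Si](C)(C)O[C@H]1C=C(C)C[C@H](OC(=O)[C@@H](OC)c3ccccc3)[C@H]2[C@]1(C)CC[C@]2(O)C(C)C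
F3 | step 9 | ethyl (3R,4R)-3-[(tert-butyldimethylsilyl)oxy]-4-methyl-4-(4-methyl-3-oxopentyl)-6-oxocyclohept-1-ene-1-carboxylate | CC(C)(C)[Si](C)(C)O[C@@H]1C=C(C(=O)OCC)CC(=O)C[C@@]1(C)CCC(=O)C(C)C
F4 | step 10 | ethyl (3R,3aS,4S,8R,8aR)-8-[(tert-butyldimethylsilyl)oxy]-3,4-dihydroxy-8a-methyl-3-(propan-2-yl)-1,2,3,3a,4,5,8,8a-octahydroazulene-6-carboxylate | CC(C)(C)[Si](C)(C)O[C@@H]1C=C(C(=O)OCC)C[C@H](O)[C@@H]2[C@@]1(C)CC[C@@]2(O)C(C)C
F5 | step 10 | (3R,3aS,4S,8R,8aR)-8-[(tert-butyldimethylsilyl)oxy]-6-(hydroxymethyl)-8a-methyl-3-(propan-2-yl)-1,2,3,3a,4,5,8,8a-octahydroazulene-3,4-diol | CC(C)(C)[Si](C)(C)O[C@@H]1C=C(CO)C[C@H](O)[C@@H]2[C@@]1(C)CC[C@@]2(O)C(C)C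
F6 | step 10 | (3R,3aS,4S,8R,8aR)-8-[(tert-butyldimethylsilyl)oxy]-6,8a-dimethyl-3-(propan-2-yl)-1,2,3,3a,4,5,8,8a-octahydroazulene-3,4-diol | CC(C)(C)[Si](C)(C)O[C@@H]1C=C(C)C[C@H](O)[C@@H]2[C@@]1(C)CC[C@@]2(O)C(C)C
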